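The rate constants come from no measurement; the rest is arithmetic.

Look at north and east.

common to all: time 12 s
- north: starting material 5.0 × 10⁻⁴ M (fed, over 5.0 s); partner 1.10 equiv; all else is in the flask from the start; the feed brings no volume worth counting
- north-west: starting material 5.0 × 10⁻⁴ M (fed, over 1.2 s); partner 1.10 equiv; all else is in the flask from the start; the feed brings no volume worth counting
- south-east: starting material 5.0 × 10⁻⁴ M; partner 1.10 equiv; everything together at the start
- east: starting material 5.0 × 10⁻⁴ M; partner 1.10 equiv (fed, over 5.0 s); all else is in the flask from the start; the feed brings no volume worth counting

    starting material + partner → target, rate k1*[starting material]*[partner]^1.5 (k1 = 9600 M⁻¹·⁵ s⁻¹)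
    partner → decomposed reagent (k2 = 0.049 s⁻¹)
    target → over-reaction product (k3 = 0.0053 s⁻¹)
    target ⇌ isomer of the product (K4 = 0.13, k4 = 0.11 s⁻¹)

1. the flask with the highest amount of target, in percent of the starting material charged ("all alike" if they lie within 1.5 percentage points) (north / north-west / south-east / east / all alike)
2. final target, as a percentage of the starting material charged, in north
3. final target, as a percentage of the starting material charged, in north-west
4. final target, as a percentage of the starting material charged, in south-east
5. final target, as a percentage of the starting material charged, in east

The two flasks hold the same charge, and in each one component runs in over 5.0 s, yet I expect them to part, and I look first at how long the partner has stood. In north the partner waits in the flask from the start, so if decay were its sole loss, c(partner) would keep 78.3% of its charge when the last starting material arrives. In east the partner enters evenly, so on the same count 88.7% of it is present at the end of the feed, while the waiting starting material has no decay step of its own.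

The rate goes with c(partner) to the power 1.50, so my yardstick is that survival raised to this power at the moment the charge is complete. It reads 0.692 for north, 0.916 for north-west, 0.835 for east and 1 for south-east. This leaves out the partner consumed by reaction, but I commit to the order it gives, with south-east first, then north-west, east and north.

Target does not stay as made. In south-east the starting material goes at the start with a pseudo-first-order constant of 0.124 s⁻¹, and the exchange of target with the isomer relaxes at 0.956 s⁻¹, faster than that. I therefore treat the exchange as a rapid equilibrium. Of the pool of target and isomer, the free share, meaning the part standing as target, is 88.5%. Over-reaction is slow beside this run, its half-life of 130 s being longer than 12 s. For south-east I let the partner's fraction, decay apart, fall with that of the starting material, and I let decay shorten the working time of the rate to 7.97 s. This estimate gives a conversion of 45.4%, so my figure for target in south-east is 40.2% of the charge.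

The forecast puts south-east first at 38.2%, with north-west 36.6%, east 34.4% and north 31.9%, holding that “Delaying the starting material wastes partner through decay”.

South-east ends highest at 38.4%, with north-west at 36.8%, east at 34.6% and north at 31.8%. With the loss of target to isomer struck out both ways, south-east ends at 43.1%. In the neighbour of north charged with 8.5 × 10⁻⁴ M, target ends at 45.3%, so the free share asks for a pool of 51.2% and isomer of 5.89%; that flask holds 5.70% of isomer at 12.0 s.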